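## Structural features

Pestalone F is an achiral benzophenone: two highly substituted benzene rings joined only through the ketone carbon. Ring A carries the ketone on C1, a free OH on C2, Cl on C3, CH3 on C4, H on C5 and OCH3 on C6. Ring B carries the ketone on C1', CHO on C2', OH on C3', H on C4', OH on C5' and a prenyl group on C6'. There is no stereocentre, so every selectivity question is one of position. The real difficulty is the carbonyl carbon, flanked by four ortho substituents and out of reach of ordinary acyl additions, together with placing one chlorine on C3 (not C5) and two different carbon groups on C2' and C6'. The fragile elements are the ortho-aroylbenzaldehyde pair (it condenses with ammonia-type nitrogen to isoindolinones and isomerises to a phthalide by hydride shift under base), the prenyl group beside a phenol (chroman formation in strong acid, attack by electrophilic halogen) and the electron-rich resorcinol ring. The key step exploits the neighbouring carbon (C1) and oxygen (C2) of ring A with OCH3 on C6: this is the carbon–oxygen pair that a nitrile oxide delivers across a 3-methoxyaryne. It also exploits the local mirror symmetry of ring B about the C1'–C4' axis, which allows a symmetric 2,6-dibromo dipole whose bromines are differentiated afterwards.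

## Logic of the disconnections

**28 ⇒ 27.** The two aryl O–CH2 acetal bonds on the C3' and C5' oxygens are cut last. The phenols must stay masked through bromination, fluoride and organolithium chemistry, and removing the masks at the end leaves no step after the most fragile compound. The gain is a neutral, lithiation-compatible ring B for all earlier steps. The demand is an acid mild enough to spare the prenyl–phenol pair and the keto aldehyde.

**27 ⇒ 26.** No skeletal bond is cut; the C2' formyl group is taken back to CH2OH. An ortho-aroylbenzaldehyde cannot coexist with the N–H imine or ammonia released in the ring opening (isoindolinone formation), so the formyl carbon is held at the alcohol level until the nitrogen has left. The gain is a robust substrate for the ring opening, whose hydroxyl also assists imine hydrolysis. The demand is a neutral, chemoselective benzylic oxidation beside a free phenol and an alkene.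

**26 ⇒ 24 (through 25).** The C1 ketone oxygen and the C2–OH are traced back to the C=N and O–N bonds of the isoxazole ring of 24. The heterocycle hides the ketone and the phenol during all organometallic steps. The gain is that no C–C bond is ever formed next to a free, crowded ketone. The demand is an N–O reduction that spares aryl chloride, alkene and acetals, and hydrolysis of a hindered imine under weak acid.

**24 ⇒ 21.** The C2'–CH2OH bond is cut to an aryl bromide and a one-carbon electrophile. The gain is a simple halogen in place of the substituent. The demand is bromine–lithium exchange that leaves the heterocycle, the chlorine and the prenyl group untouched.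

**21 ⇒ 17 + 18.** The C6'–CH2 bond is cut. The prenyl group cannot be present earlier: the dipole would add to its alkene intramolecularly and electrophilic chlorine would attack it. The gain is a mirror-symmetric dibromide, so no question of which bromine reacts first. The demand is exactly one exchange and substitution at the primary carbon of 18.

**17 ⇒ 16.** The C3–Cl bond is cut. A chlorine on the aryne would polarise it against the methoxy group, so it is added after the cycloaddition. The gain is an aryne with a single directing group. The demand is chlorination at the position para to OCH3 rather than at C5 or at the ring B C–H.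

**16 ⇒ 8 + 14 (through 15).** The C1–C(imine) and C2–O bonds are cut together, opening the isoxazole ring. This replaces a hopeless carbonyl addition by a cycloaddition at a planar aryne and an sp carbon. The gain is two fragments of similar size, each three or four steps from a commercial phenol. The demand is regioselectivity: carbon to C1, oxygen to C2.

**8 ⇒ 6 ⇒ 2 ⇒ 1.** The O–S bond of the triflate, the C–Si bond and the carbamate C–O bond are cut in turn. Silicon must sit between two oxygens, a position reached by cooperative directed metalation and not by electrophilic substitution. The gain is commercial 1. The demand is lithiation between the two oxygen groups and a carbamate that leaves under mild conditions.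

**14 ⇒ 12 ⇒ 11 ⇒ 10 ⇒ 9.** The dipole is taken back to the aldoxime, the aldehyde, the two C–Br bonds and the two acetal O–C bonds. Commercial 9 already holds the carbon skeleton and oxygen pattern of ring B. The demand is dibromination at the two positions flanking the formyl group, not at the position between the oxygens.

## Other disconnections considered

**Alternative 1:** The cut runs through ring B at C1'–C2', unravelling the ring into the polycarbonyl chain of A1. A1 is a 2,2-dimethyl-1,3-dioxin-4-one with a 2,4-dioxopentyl chain, the prenyl group on the central carbon and the silyl-protected ring A carbinol at the end. Forward, Et3N and then acid would fold A1 by intramolecular aldol condensation and dehydration into benzodioxinone A2.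
- In its favour: the ring B pattern follows from chain connectivity with no positional ambiguity, the prenyl group enters by enolate alkylation, the conditions are mild, and ring A arrives with its chlorine. On these points it is the better plan.
- Against it here: A2 holds the inter-ring carbon at the carbinol level and the future formyl carbon at the carboxyl level. Desilylation, oxidation to the crowded ketone and a lactone-to-aldehyde reduction must follow, the last beside a ketone that invites lactol and phthalide formation. A1 itself needs acylation with a hindered alpha-silyloxy arylacetyl unit and regiocontrolled C-prenylation between two carbonyl groups.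
- Comparison: it is a stepwise ionic closure of a carbocycle, against a cycloaddition that joins two finished arenes directly at the ketone oxidation level. The chosen plan should be shorter, since both its fragments come from commercial phenols in three or four steps.

**Alternative 2:** Ring A is dismantled at C1–C2, C5–C6 and C2–C3, leaving cyclobutenone A3 and the ring B-substituted methoxyalkyne A4. Heating would open A3 to a chlorovinylketene that adds to A4 in a (2+2) cycloaddition; 4-pi opening and 6-pi closure then give phenol A5 (Danheiser benzannulation).
- In its favour: the chlorine is placed by the structure of A3 and not by an electrophilic substitution, a clear advantage over the chosen plan. The regiochemistry follows from the polarisation of the ynol ether, and the C2 phenol appears free.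
- Against it here: A4 presupposes a finished pentasubstituted ring B aldehyde, so the sequential metalations of ring B are moved earlier and lengthened, not avoided. A3 is a sensitive non-commercial reagent. The thermal cascade must tolerate a bulky propargylic group and a nearby prenyl alkene that can also trap ketenes. A5 is again a carbinol to be desilylated and oxidised.
- Comparison: in carrying the formyl carbon as a protected CH2OH to a late oxidation the two plans are equal. In step count the chosen plan should be ahead.

**Alternative 3:** Ring B is cut at C2'–C3' and C6'–C1' into the electron-rich triene A6 (a 1-methoxy-1,3-bis(silyloxy)diene with the prenyl chain on its terminus) and alkynoate A7, which carries the ring A carbinol. Forward, a (4+2) cycloaddition followed by loss of methanol and the silyl groups would give resorcylate A8.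
- In its favour: it is as convergent as the chosen plan (two fragments, two bonds, one ring), the polarity of the partners is matched, A6 derives from a simple beta-keto ester, and ring A again enters with its chlorine in place, which is better than a late chlorination.
- Against it here: the C6'–C1' bond must form between the substituted diene terminus and the alkyne carbon bearing the bulky silyloxy(aryl)methyl group, in a bimolecular thermal reaction of a hydrolytically labile diene. Open-chain Michael-type addition is a likely diversion. A8 needs carbinol-to-ketone oxidation and ester-to-aldehyde adjustment, with lactonisation to a phthalide open once the carbinol is freed.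
- Comparison: it forms a carbocycle by Diels–Alder reaction and aromatisation, against a heterocycle-forming dipolar addition. The steps after the key step should be similar in number, but more are needed before it.

Key step: step 8

Assumption: the target is the achiral structure of the SMILES; hindered rotation about the aryl–heteroaryl bond in 21–24 would give at most racemic atropisomers that converge on ring opening, and oxime 12 is drawn E although either geometry serves.

## Route

Step 1
Reactants: 1 3-methoxy-5-methylphenol
Product: 2 3-methoxy-5-methylphenyl N-isopropylcarbamate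
Conditions: i-PrNCO, Et3N (cat.), CH2Cl2, rt
Reagents that add atoms: isopropyl isocyanate, CC(C)N=C=O
Why: Base-catalysed addition of the phenol to the isocyanate (carbamoylation). The N-monoalkyl carbamate is chosen because it becomes a strong directing group after N-silylation and is removed later by amines under mild conditions.

Step 2
Reactants: 2 3-methoxy-5-methylphenyl N-isopropylcarbamate
Product: 6 3-methoxy-5-methyl-2-(trimethylsilyl)phenyl N-isopropylcarbamate, via N-silyl carbamate 3 (not isolated), via aryllithium 4 (not isolated), via bis-silyl carbamate 5 (not isolated)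
Conditions: TBSOTf, TMEDA, Et2O, 0 °C → rt; n-BuLi, TMEDA, −78 °C; TMSCl, −78 °C → rt; aq. NaHSO4
Reagents that add atoms: chlorotrimethylsilane, C[Si](C)(C)Cl
Why: Directed ortho-metalation: the N-silylated carbamate and the methoxy group jointly acidify the C–H between them, so lithiation should occur there and TMSCl traps the anion at −78 °C before an anionic Fries shift. The N–Si bond is hydrolysed on acidic work-up.

Step 3
Reactants: 6 3-methoxy-5-methyl-2-(trimethylsilyl)phenyl N-isopropylcarbamate
Product: 8 3-methoxy-5-methyl-2-(trimethylsilyl)phenyl trifluoromethanesulfonate, via silylphenol 7 (not isolated)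
Conditions: Et2NH, DBU, MeCN, 40 °C; then PhNTf2, rt
Reagents that add atoms: N-phenylbis(trifluoromethanesulfonimide), O=S(=O)(N(c1ccccc1)S(=O)(=O)C(F)(F)F)C(F)(F)F
Why: DBU deprotonates the N–H carbamate, which fragments (E1cB) to the phenoxide and isopropyl isocyanate, scavenged by Et2NH. The phenoxide is triflated in the same flask, so the desilylation-prone ortho-silylphenol is never isolated.

Step 4
Reactants: 9 3,5-dihydroxybenzaldehyde
Product: 10 3,5-bis(methoxymethoxy)benzaldehyde
Conditions: MOMCl, i-Pr2NEt, CH2Cl2, 0 °C → rt
Reagents that add atoms: chloromethyl methyl ether, COCCl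
Why: Williamson-type O-alkylation of both phenols. MOM ethers withstand NBS, fluoride and organolithiums, assist the later bromine–lithium exchanges by chelation and leave in dilute acid.

Step 5
Reactants: 10 3,5-bis(methoxymethoxy)benzaldehyde
Product: 11 2,6-dibromo-3,5-bis(methoxymethoxy)benzaldehyde
Conditions: NBS (2.2 equiv), MeCN, 0 °C → rt
Reagents that add atoms: N-bromosuccinimide, O=C1CCC(=O)N1Br
Why: Electrophilic aromatic bromination. C2 and C6 are each ortho to one and para to the other alkoxy group, whereas C4 lies shielded between two alkoxy groups, so two equivalents should give the symmetric dibromide.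

Step 6
Reactants: 11 2,6-dibromo-3,5-bis(methoxymethoxy)benzaldehyde
Product: 12 (E)-2,6-dibromo-3,5-bis(methoxymethoxy)benzaldehyde oxime
Conditions: NH2OH·HCl, NaOAc, EtOH/H2O, 60 °C
Reagents that add atoms: hydroxylamine hydrochloride, NO.Cl
Why: Condensation of the aldehyde with hydroxylamine (oxime formation). The ortho bromines slow but do not block addition to a formyl group, and the buffered medium spares the MOM ethers.

Step 7
Reactants: 12 (E)-2,6-dibromo-3,5-bis(methoxymethoxy)benzaldehyde oxime
Product: 14 2,6-dibromo-3,5-bis(methoxymethoxy)benzonitrile oxide, via hydroximoyl chloride 13 (not isolated)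
Conditions: NCS, DMF, rt; then Et3N, 0 °C
Reagents that add atoms: none
Why: NCS chlorinates the aldoxime C–H and Et3N then removes HCl (1,3-dehydrochlorination) to give the nitrile oxide. The two ortho bromines block dimerisation to the furoxan, so the dipole should be isolable like other 2,6-disubstituted benzonitrile oxides.

Step 8
Reactants: 8 3-methoxy-5-methyl-2-(trimethylsilyl)phenyl trifluoromethanesulfonate; 14 2,6-dibromo-3,5-bis(methoxymethoxy)benzonitrile oxide
Product: 16 3-[2,6-dibromo-3,5-bis(methoxymethoxy)phenyl]-4-methoxy-6-methyl-1,2-benzisoxazole, via aryne 15 (not isolated)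
Conditions: CsF (3 equiv), 8 (1.5 equiv), MeCN, rt
Reagents that add atoms: none
Why: Fluoride attacks silicon of 8 and loss of triflate from the aryl anion gives aryne 15, whose triple bond is distorted by the inductively withdrawing C6 methoxy group so that C2, the carbon remote from that oxygen, is the more electrophilic end. Nitrile oxide 14 adds in a concerted but asynchronous (3+2) cycloaddition: its nucleophilic oxygen bonds to C2 and its carbon to C1, where developing negative charge is stabilised next to the methoxy group. The closest known reaction type is the (3+2) cycloaddition of nitrile oxides with arynes from ortho-silylaryl triflates to give 3-substituted 1,2-benzisoxazoles. The one new ring, the five-membered isoxazole, is closed in this intermolecular cycloaddition by formation of the C1–C and C2–O bonds in a single event, not by a separate cyclisation. No stereocentre is formed. The step needs regioselectivity, secured by the single methoxy group on the aryne and by keeping chlorine, which would polarise the aryne the other way, off the ring until step 9. It also needs cross-addition to outrun dipole dimerisation, secured by the two ortho bromines of 14. Because the reacting carbon of the dipole is sp-hybridised and the aryne is planar, the four ortho substituents that defeat carbonyl additions can be accommodated, and the excess of 8 covers aryne lost to side reactions.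

Step 9
Reactants: 16 3-[2,6-dibromo-3,5-bis(methoxymethoxy)phenyl]-4-methoxy-6-methyl-1,2-benzisoxazole
Product: 17 7-chloro-3-[2,6-dibromo-3,5-bis(methoxymethoxy)phenyl]-4-methoxy-6-methyl-1,2-benzisoxazole
Conditions: NCS (1.05 equiv), Ph3P=S (5 mol%), MeCN, rt → 40 °C
Reagents that add atoms: N-chlorosuccinimide, O=C1CCC(=O)N1Cl
Why: Electrophilic aromatic chlorination under neutral conditions. C7 is para to the methoxy group and ortho to the ring oxygen, whereas C5 is wedged between OCH3 and CH3, and the only ring B C–H is buried between two MOM ethers on a ring deactivated by two bromines and the azole.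

Step 10
Reactants: 17 7-chloro-3-[2,6-dibromo-3,5-bis(methoxymethoxy)phenyl]-4-methoxy-6-methyl-1,2-benzisoxazole; 18 prenyl bromide (1-bromo-3-methylbut-2-ene)
Product: 21 3-[2-bromo-3,5-bis(methoxymethoxy)-6-(3-methylbut-2-enyl)phenyl]-7-chloro-4-methoxy-6-methyl-1,2-benzisoxazole, via aryllithium 19 (not isolated), via arylcopper 20 (not isolated)
Conditions: n-BuLi (1.05 equiv), THF, −78 °C; CuBr·SMe2, −78 → −40 °C; 18, −78 → 0 °C
Reagents that add atoms: none
Why: Bromine–lithium exchange, assisted by the neighbouring MOM ether, is faster than deprotonation at −78 °C and should stop after one exchange because a second would build a dianion. Transmetalation to copper and allylic substitution on 18 should give the linear prenyl arene, since attack at the tertiary terminus would place a quaternary carbon on a di-ortho-substituted ring.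

Step 11
Reactants: 21 3-[2-bromo-3,5-bis(methoxymethoxy)-6-(3-methylbut-2-enyl)phenyl]-7-chloro-4-methoxy-6-methyl-1,2-benzisoxazole
Product: 24 [2-(7-chloro-4-methoxy-6-methyl-1,2-benzisoxazol-3-yl)-4,6-bis(methoxymethoxy)-3-(3-methylbut-2-enyl)phenyl]methanol, via aryllithium 22 (not isolated), via aldehyde 23 (not isolated)
Conditions: n-BuLi, THF, −78 °C; DMF, −78 → 0 °C; then MeOH, NaBH4, 0 °C; aq. NH4Cl
Reagents that add atoms: N,N-dimethylformamide, CN(C)C=O
Why: A second bromine–lithium exchange, formylation with DMF (Bouveault aldehyde synthesis) and borohydride reduction in the same flask. The formyl carbon is parked as CH2OH so that no aldehyde is present when the nitrogen is released in step 12, which would otherwise close an isoindolinone.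

Step 12
Reactants: 24 [2-(7-chloro-4-methoxy-6-methyl-1,2-benzisoxazol-3-yl)-4,6-bis(methoxymethoxy)-3-(3-methylbut-2-enyl)phenyl]methanol
Product: 26 (3-chloro-2-hydroxy-6-methoxy-4-methylphenyl)[2-(hydroxymethyl)-3,5-bis(methoxymethoxy)-6-(3-methylbut-2-enyl)phenyl]methanone, via ketimine 25 (not isolated)
Conditions: Mo(CO)6, MeCN/H2O, 80 °C; then AcOH/THF/H2O, rt
Reagents that add atoms: water, O
Why: Mo(CO)6 binds the ring nitrogen and inserts into the weak N–O bond (reductive N–O cleavage of an isoxazole), giving the ortho-hydroxyaryl N–H ketimine without touching aryl chloride, alkene or acetals. Hydrolysis in dilute acetic acid is helped by the neighbouring CH2OH, which adds to the iminium carbon to form a five-membered N,O-ketal that expels ammonia. Product 26 may sit in equilibrium with its cyclic hemiketal.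

Step 13
Reactants: 26 (3-chloro-2-hydroxy-6-methoxy-4-methylphenyl)[2-(hydroxymethyl)-3,5-bis(methoxymethoxy)-6-(3-methylbut-2-enyl)phenyl]methanone
Product: 27 2-(3-chloro-2-hydroxy-6-methoxy-4-methylbenzoyl)-4,6-bis(methoxymethoxy)-3-(3-methylbut-2-enyl)benzaldehyde
Conditions: MnO2 (activated, excess), CH2Cl2, rt
Reagents that add atoms: none
Why: Heterogeneous MnO2 oxidation is selective for the electron-rich benzylic alcohol and stops at the aldehyde. The hydrogen-bonded phenol and the prenyl group should be spared, and the neutral medium avoids the base-induced hydride shift of the keto aldehyde to a phthalide.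

Step 14
Reactants: 27 2-(3-chloro-2-hydroxy-6-methoxy-4-methylbenzoyl)-4,6-bis(methoxymethoxy)-3-(3-methylbut-2-enyl)benzaldehyde
Product: 28 pestalone F, 2-(3-chloro-2-hydroxy-6-methoxy-4-methylbenzoyl)-4,6-dihydroxy-3-(3-methylbut-2-enyl)benzaldehyde
Conditions: 3 M HCl (aq), MeOH, rt → 40 °C
Reagents that add atoms: none
Why: Acid-catalysed solvolysis of the two aryl MOM acetals. Dilute acid near room temperature should cleave them faster than it protonates the trisubstituted alkene, and the aqueous medium returns any dimethyl acetal of the aldehyde.

## Compound list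

1 | 3-methoxy-5-methylphenol | COc1cc(C)cc(O)c1 | starting material
2 | 3-methoxy-5-methylphenyl N-isopropylcarbamate | COc1cc(C)cc(OC(=O)NC(C)C)c1 | intermediate
3 | 3-methoxy-5-methylphenyl N-(tert-butyldimethylsilyl)-N-isopropylcarbamate | COc1cc(C)cc(OC(=O)N(C(C)C)[Si](C)(C)C(C)(C)C)c1 | intermediate (not isolated)
4 | {2-[N-(tert-butyldimethylsilyl)-N-isopropylcarbamoyloxy]-6-methoxy-4-methylphenyl}lithium | COc1cc(C)cc(OC(=O)N(C(C)C)[Si](C)(C)C(C)(C)C)c1[Li] | intermediate (not isolated)
5 | 3-methoxy-5-methyl-2-(trimethylsilyl)phenyl N-(tert-butyldimethylsilyl)-N-isopropylcarbamate | COc1cc(C)cc(OC(=O)N(C(C)C)[Si](C)(C)C(C)(C)C)c1[Si](C)(C)C | intermediate (not isolated)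
6 | 3-methoxy-5-methyl-2-(trimethylsilyl)phenyl N-isopropylcarbamate | COc1cc(C)cc(OC(=O)NC(C)C)c1[Si](C)(C)C | intermediate
7 | 3-methoxy-5-methyl-2-(trimethylsilyl)phenol | COc1cc(C)cc(O)c1[Si](C)(C)C | intermediate (not isolated)
8 | 3-methoxy-5-methyl-2-(trimethylsilyl)phenyl trifluoromethanesulfonate | COc1cc(C)cc(OS(=O)(=O)C(F)(F)F)c1[Si](C)(C)C | intermediate
9 | 3,5-dihydroxybenzaldehyde | O=Cc1cc(O)cc(O)c1 | starting material
10 | 3,5-bis(methoxymethoxy)benzaldehyde | COCOc1cc(C=O)cc(OCOC)c1 | intermediate
11 | 2,6-dibromo-3,5-bis(methoxymethoxy)benzaldehyde | COCOc1cc(OCOC)c(Br)c(C=O)c1Br | intermediate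
12 | (E)-2,6-dibromo-3,5-bis(methoxymethoxy)benzaldehyde oxime | COCOc1cc(OCOC)c(Br)c(/C=N/O)c1Br | intermediate
13 | 2,6-dibromo-N-hydroxy-3,5-bis(methoxymethoxy)benzimidoyl chloride | COCOc1cc(OCOC)c(Br)c(C(Cl)=NO)c1Br | intermediate (not isolated)
14 | 2,6-dibromo-3,5-bis(methoxymethoxy)benzonitrile oxide | COCOc1cc(OCOC)c(Br)c(C#[N+][O-])c1Br | intermediate
15 | 3-methoxy-5-methylbenzyne (1,2-didehydro-3-methoxy-5-methylbenzene) | COC1=CC(C)=CC#C1 | intermediate (not isolated)
16 | 3-[2,6-dibromo-3,5-bis(methoxymethoxy)phenyl]-4-methoxy-6-methyl-1,2-benzisoxazole | COc1cc(C)cc2onc(-c3c(Br)c(OCOC)cc(OCOC)c3Br)c12 | intermediate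
17 | 7-chloro-3-[2,6-dibromo-3,5-bis(methoxymethoxy)phenyl]-4-methoxy-6-methyl-1,2-benzisoxazole | COc1cc(C)c(Cl)c2onc(-c3c(Br)c(OCOC)cc(OCOC)c3Br)c12 | intermediate
18 | prenyl bromide (1-bromo-3-methylbut-2-ene) | CC(C)=CCBr | starting material
19 | [3-bromo-2-(7-chloro-4-methoxy-6-methyl-1,2-benzisoxazol-3-yl)-4,6-bis(methoxymethoxy)phenyl]lithium | COc1cc(C)c(Cl)c2onc(-c3c([Li])c(OCOC)cc(OCOC)c3Br)c12 | intermediate (not isolated)
20 | [3-bromo-2-(7-chloro-4-methoxy-6-methyl-1,2-benzisoxazol-3-yl)-4,6-bis(methoxymethoxy)phenyl]copper | COc1cc(C)c(Cl)c2onc(-c3c([Cu])c(OCOC)cc(OCOC)c3Br)c12 | intermediate (not isolated)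
21 | 3-[2-bromo-3,5-bis(methoxymethoxy)-6-(3-methylbut-2-enyl)phenyl]-7-chloro-4-methoxy-6-methyl-1,2-benzisoxazole | COc1cc(C)c(Cl)c2onc(-c3c(CC=C(C)C)c(OCOC)cc(OCOC)c3Br)c12 | intermediate
22 | [2-(7-chloro-4-methoxy-6-methyl-1,2-benzisoxazol-3-yl)-4,6-bis(methoxymethoxy)-3-(3-methylbut-2-enyl)phenyl]lithium | COc1cc(C)c(Cl)c2onc(-c3c(CC=C(C)C)c(OCOC)cc(OCOC)c3[Li])c12 | intermediate (not isolated)
23 | 2-(7-chloro-4-methoxy-6-methyl-1,2-benzisoxazol-3-yl)-4,6-bis(methoxymethoxy)-3-(3-methylbut-2-enyl)benzaldehyde | COc1cc(C)c(Cl)c2onc(-c3c(CC=C(C)C)c(OCOC)cc(OCOC)c3C=O)c12 | intermediate (not isolated)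
24 | [2-(7-chloro-4-methoxy-6-methyl-1,2-benzisoxazol-3-yl)-4,6-bis(methoxymethoxy)-3-(3-methylbut-2-enyl)phenyl]methanol | COc1cc(C)c(Cl)c2onc(-c3c(CC=C(C)C)c(OCOC)cc(OCOC)c3CO)c12 | intermediate
25 | 2-chloro-6-{[2-(hydroxymethyl)-3,5-bis(methoxymethoxy)-6-(3-methylbut-2-enyl)phenyl](imino)methyl}-5-methoxy-3-methylphenol | COc1cc(C)c(Cl)c(O)c1C(=N)c1c(CO)c(OCOC)cc(OCOC)c1CC=C(C)C | intermediate (not isolated)
26 | (3-chloro-2-hydroxy-6-methoxy-4-methylphenyl)[2-(hydroxymethyl)-3,5-bis(methoxymethoxy)-6-(3-methylbut-2-enyl)phenyl]methanone | COc1cc(C)c(Cl)c(O)c1C(=O)c1c(CO)c(OCOC)cc(OCOC)c1CC=C(C)C | intermediate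
27 | 2-(3-chloro-2-hydroxy-6-methoxy-4-methylbenzoyl)-4,6-bis(methoxymethoxy)-3-(3-methylbut-2-enyl)benzaldehyde | COc1cc(C)c(Cl)c(O)c1C(=O)c1c(C=O)c(OCOC)cc(OCOC)c1CC=C(C)C | intermediate
28 | pestalone F, 2-(3-chloro-2-hydroxy-6-methoxy-4-methylbenzoyl)-4,6-dihydroxy-3-(3-methylbut-2-enyl)benzaldehyde | COc1cc(C)c(Cl)c(O)c1C(=O)c1c(C=O)c(O)cc(O)c1CC=C(C)C | target

## Step count and least certain steps

Total: 14 steps. Longest linear sequence: 11 steps (9 to 28, steps 4–14); the other branch (1 to 8) has 3 steps before joining at step 8.

**Step 8 (key step).** Steric repulsion between the ortho bromines of the dipole and the methoxy group works against the electronic bias of the aryne, so regiocontrol may erode. The crowded cycloaddition may also be slow enough for the aryne to be consumed by fluoride or solvent. The fallback drops the aryne and builds the same heterocycle on a cyclic 1,3-dione, where the dipole carbon can only bond to the central carbon.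
- It sets out from 14 and commercial 5-methylcyclohexane-1,3-dione: enolate addition to the nitrile oxide and cyclocondensation (Et3N, EtOH, rt) should give racemic 3-[2,6-dibromo-3,5-bis(methoxymethoxy)phenyl]-6-methyl-6,7-dihydro-1,2-benzisoxazol-4(5H)-one F1.
- Alpha-bromination and loss of HBr in one flask (CuBr2, LiBr, MeCN, reflux) should aromatise it to 3-[2,6-dibromo-3,5-bis(methoxymethoxy)phenyl]-6-methyl-1,2-benzisoxazol-4-ol F2.
- O-Methylation (MeI, K2CO3, acetone) returns to the route at 16.

**Step 9.** Chlorination may occur in part at C5 or at the ring B C–H, or go on to a dichloride, because all three positions are activated by oxygen. The fallback replaces electronic control by steric control.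
- From 16, C–H borylation ([Ir(OMe)(cod)]2, 4,4'-di-tert-butyl-2,2'-bipyridine, B2pin2, THF, 80 °C) should take the only C–H not flanked by two freely rotating substituents, giving 3-[2,6-dibromo-3,5-bis(methoxymethoxy)phenyl]-4-methoxy-6-methyl-7-(4,4,5,5-tetramethyl-1,3,2-dioxaborolan-2-yl)-1,2-benzisoxazole F3.
- Chlorodeboronation (CuCl2, MeOH/H2O, 80 °C) returns to the route at 17.

**Step 10.** Substitution may occur at the tertiary end of the allyl system, a second bromine may exchange, or the aryllithium may be quenched by proton transfer from the acidic ring B C–H. The fallback removes the allylic regiochemistry question.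
- From 17, the same exchange and copper transmetalation with allyl bromide should give 3-[2-allyl-6-bromo-3,5-bis(methoxymethoxy)phenyl]-7-chloro-4-methoxy-6-methyl-1,2-benzisoxazole F4.
- Cross-metathesis with 2-methylbut-2-ene (second-generation Grubbs catalyst, CH2Cl2, 40 °C) returns to the route at 21.

**Step 12.** Insertion of the metal into the hindered N–O bond may be sluggish, long heating with the metal carbonyl may move the prenyl double bond, and stronger acid would ionise the electron-rich benzylic alcohol, letting the imine nitrogen capture the cation. The fallback replaces thermal coordination and insertion by outer-sphere electron transfer at low temperature: from 24, SmI2 in THF/MeOH at 0 °C should give 25, which is hydrolysed as before, returning to the route at 26. This fallback makes no compound outside the list (F0).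

**Step 14.** The C5' phenol may cyclise onto the prenyl alkene under acid (chroman formation), and the aldehyde may be acetalised. The fallback avoids protic acid.
- From 27, TMSOTf and 2,2'-bipyridyl in CH2Cl2 at 0 °C should exchange the MOM groups (and silylate the free phenol), giving 2-{3-chloro-6-methoxy-4-methyl-2-[(trimethylsilyl)oxy]benzoyl}-3-(3-methylbut-2-enyl)-4,6-bis[(trimethylsilyl)oxy]benzaldehyde F5.
- Neutral hydrolysis with water returns to the route at 28.

## Further compounds

F1 | step 8 | 3-[2,6-dibromo-3,5-bis(methoxymethoxy)phenyl]-6-methyl-6,7-dihydro-1,2-benzisoxazol-4(5H)-one (racemic) | CC1CC(=O)c2c(-c3c(Br)c(OCOC)cc(OCOC)c3Br)noc2C1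
F2 | step 8 | 3-[2,6-dibromo-3,5-bis(methoxymethoxy)phenyl]-6-methyl-1,2-benzisoxazol-4-ol | Cc1cc(O)c2c(-c3c(Br)c(OCOC)cc(OCOC)c3Br)noc2c1
F3 | step 9 | 3-[2,6-dibromo-3,5-bis(methoxymethoxy)phenyl]-4-methoxy-6-methyl-7-(4,4,5,5-tetramethyl-1,3,2-dioxaborolan-2-yl)-1,2-benzisoxazole | COc1cc(C)c(B3OC(C)(C)C(C)(C)O3)c2onc(-c3c(Br)c(OCOC)cc(OCOC)c3Br)c12
F4 | step 10 | 3-[2-allyl-6-bromo-3,5-bis(methoxymethoxy)phenyl]-7-chloro-4-methoxy-6-methyl-1,2-benzisoxazole | COc1cc(C)c(Cl)c2onc(-c3c(CC=C)c(OCOC)cc(OCOC)c3Br)c12
F0 | step 12 | none | none
F5 | step 14 | 2-{3-chloro-6-methoxy-4-methyl-2-[(trimethylsilyl)oxy]benzoyl}-3-(3-methylbut-2-enyl)-4,6-bis[(trimethylsilyl)oxy]benzaldehyde | COc1cc(C)c(Cl)c(O[Si](C)(C)C)c1C(=O)c1c(C=O)c(O[Si](C)(C)C)cc(O[Si](C)(C)C)c1CC=C(C)C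
A1 | alternative 1 | 6-{5-(tert-butyldimethylsilyloxy)-5-[2-(tert-butyldimethylsilyloxy)-3-chloro-6-methoxy-4-methylphenyl]-3-(3-methylbut-2-enyl)-2,4-dioxopentyl}-2,2-dimethyl-4H-1,3-dioxin-4-one (racemic, mixture of diastereomers) | CC1(C)OC(=O)C=C(CC(=O)C(CC=C(C)C)C(=O)C(O[Si](C)(C)C(C)(C)C)c2c(OC)cc(C)c(Cl)c2O[Si](C)(C)C(C)(C)C)O1
A2 | alternative 1 | 5-{(tert-butyldimethylsilyloxy)[2-(tert-butyldimethylsilyloxy)-3-chloro-6-methoxy-4-methylphenyl]methyl}-7-hydroxy-2,2-dimethyl-6-(3-methylbut-2-enyl)-4H-1,3-benzodioxin-4-one (racemic) | CC1(C)Oc2cc(O)c(CC=C(C)C)c(C(O[Si](C)(C)C(C)(C)C)c3c(OC)cc(C)c(Cl)c3O[Si](C)(C)C(C)(C)C)c2C(=O)O1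
A3 | alternative 2 | 4-chloro-3-methylcyclobut-2-enone (racemic) | CC1=CC(=O)C1Cl
A4 | alternative 2 | 1-[2-(tert-butyldimethylsilyloxymethyl)-3,5-bis(methoxymethoxy)-6-(3-methylbut-2-enyl)phenyl]-1-(tert-butyldimethylsilyloxy)-3-methoxyprop-2-yne (racemic) | COC#CC(O[Si](C)(C)C(C)(C)C)c1c(CO[Si](C)(C)C(C)(C)C)c(OCOC)cc(OCOC)c1CC=C(C)C
A5 | alternative 2 | 2-{[2-(tert-butyldimethylsilyloxymethyl)-3,5-bis(methoxymethoxy)-6-(3-methylbut-2-enyl)phenyl](tert-butyldimethylsilyloxy)methyl}-6-chloro-3-methoxy-5-methylphenol (racemic) | COc1cc(C)c(Cl)c(O)c1C(O[Si](C)(C)C(C)(C)C)c1c(CO[Si](C)(C)C(C)(C)C)c(OCOC)cc(OCOC)c1CC=C(C)C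
A6 | alternative 3 | 1-methoxy-7-methyl-1,3-bis(trimethylsilyloxy)octa-1,3,6-triene | COC(O[Si](C)(C)C)=CC(O[Si](C)(C)C)=CCC=C(C)C
A7 | alternative 3 | methyl 4-(tert-butyldimethylsilyloxy)-4-[2-(tert-butyldimethylsilyloxy)-3-chloro-6-methoxy-4-methylphenyl]but-2-ynoate (racemic) | COC(=O)C#CC(O[Si](C)(C)C(C)(C)C)c1c(OC)cc(C)c(Cl)c1O[Si](C)(C)C(C)(C)C
A8 | alternative 3 | methyl 2-{(tert-butyldimethylsilyloxy)[2-(tert-butyldimethylsilyloxy)-3-chloro-6-methoxy-4-methylphenyl]methyl}-4,6-dihydroxy-3-(3-methylbut-2-enyl)benzoate (racemic) | COC(=O)c1c(O)cc(O)c(CC=C(C)C)c1C(O[Si](C)(C)C(C)(C)C)c1c(OC)cc(C)c(Cl)c1O[Si](C)(C)C(C)(C)C
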